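## Retrosynthetic overview

1. The cyclobutane is made first: head-to-tail [2+2] photodimerisation of two molecules of 3,4,5-trimethoxycinnamic acid 1 gives the α-truxillic-type diacid 2 and sets all four stereocentres in one step.
2. The two dihydropyridinone rings are not built; they are bought intact as lactam 3 and carried as its N-silyl derivative 4.
3. Key disconnection: the two exocyclic imide C–N bonds, cut back to the diacyl difluoride 5 (made in the flask from 2) and 4; forming both bonds in one flask gives the target 6.
4. Ring order: cyclobutane (step 1), then attachment of the two preformed lactam rings (step 3); no protecting groups.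

Assumption: the four descriptors in the SMILES describe the α-truxillic arrangement (aryls trans to each other across the ring, acyl groups trans to each other), which has an inversion centre and is achiral, so "single enantiomer" is read as this single meso diastereomer and only relative configuration has to be controlled.

## Route

Step 1
Reactants: 1 (E)-3,4,5-trimethoxycinnamic acid (two molecules)
Product: 2 hexamethoxy-α-truxillic acid, (1α,2α,3β,4β)-2,4-bis(3,4,5-trimethoxyphenyl)cyclobutane-1,3-dicarboxylic acid
Conditions: hν (365 nm LED), microcrystalline 1 as a stirred hexane slurry, 20 °C, 48 h; triturate with CHCl3 to remove unreacted 1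
Reagents that add atoms: none
Why: Topochemical [2+2] photodimerisation (Schmidt's rule) in a head-to-tail (α-type) crystal, where inversion-related C=C bonds lie parallel and under about 4.2 Å apart; suprafacial addition keeps each aryl trans to its own carboxyl and joins the halves antiparallel, fixing all four stereocentres in the centrosymmetric α-truxillic arrangement.

Step 2
Reactants: 3 5,6-dihydropyridin-2(1H)-one
Product: 4 1-(trimethylsilyl)-5,6-dihydropyridin-2(1H)-one
Conditions: Me3SiCl (1.1 equiv), Et3N (1.2 equiv), toluene, 0 °C to rt; filter under argon, Kugelrohr distillation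
Reagents that add atoms: chlorotrimethylsilane, C[Si](C)(C)Cl
Why: Standard N-silylation of a secondary lactam with a chlorosilane and an amine base; 4 equilibrates with its O-silyl lactim tautomer and carries no stereocentre.

Step 3
Reactants: 2 hexamethoxy-α-truxillic acid; 4 1-(trimethylsilyl)-5,6-dihydropyridin-2(1H)-one (2.3 equiv)
Product: 6 piplartine-dimer A, via hexamethoxy-α-truxilloyl difluoride 5 (not isolated)
Conditions: (Me4N)SCF3 (2.2 equiv), CH2Cl2, rt, 1 h; filter under argon; then 4, [Bu4N][Ph3SiF2] (10 mol % relative to 2), CH2Cl2–MeCN, 0 °C to rt, slow N2 sweep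
Reagents that add atoms: tetramethylammonium trifluoromethanethiolate, C[N+](C)(C)C.[S-]C(F)(F)F (supplies the fluorine of 5; none of its atoms remains in 6)
Why: Proposed new method: fluoride-chain desilylative N-acylation of a silyl lactam by an acyl fluoride — after the known base-free deoxyfluorination of 2 to 5, catalytic fluoride from [Bu4N][Ph3SiF2] strips Me3Si from 4 as gaseous Me3SiF, the free lactamate attacks the C(=O)F group (at N directly, or at O followed by a Mumm-type 1,3 O-to-N acyl shift) and expels fluoride, which carries the chain, so both imide C–N bonds form with the strong Si–F bond as driving force and without stoichiometric base or a ketene-prone acid chloride, leaving the four existing stereocentres untouched; the closest known reaction types are the uncatalysed acylation of N-silyl lactams by acid chlorides, fluoride- or bifluoride-catalysed silicon–fluoride exchange of silyl ethers with sulfonyl fluorides, and fluoride-promoted amidation of acyl fluorides with silylamines.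

## Compound list

1 | (E)-3-(3,4,5-trimethoxyphenyl)prop-2-enoic acid (3,4,5-trimethoxycinnamic acid) | COc1cc(/C=C/C(=O)O)cc(OC)c1OC | starting material
2 | (1α,2α,3β,4β)-2,4-bis(3,4,5-trimethoxyphenyl)cyclobutane-1,3-dicarboxylic acid (hexamethoxy-α-truxillic acid; centrosymmetric, each CO2H cis to one neighbouring aryl and trans to the other) | COc1cc([C@H]2[C@H](C(=O)O)[C@H](c3cc(OC)c(OC)c(OC)c3)[C@H]2C(=O)O)cc(OC)c1OC | intermediate
3 | 5,6-dihydropyridin-2(1H)-one | O=C1C=CCCN1 | starting material
4 | 1-(trimethylsilyl)-5,6-dihydropyridin-2(1H)-one (N-silyl lactam, in equilibrium with the O-silyl lactim) | C[Si](C)(C)N1CCC=CC1=O | intermediate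
5 | (1α,2α,3β,4β)-2,4-bis(3,4,5-trimethoxyphenyl)cyclobutane-1,3-dicarbonyl difluoride (hexamethoxy-α-truxilloyl difluoride) | COc1cc([C@H]2[C@H](C(=O)F)[C@H](c3cc(OC)c(OC)c(OC)c3)[C@H]2C(=O)F)cc(OC)c1OC | intermediate
6 | piplartine-dimer A, 1,1'-{[(1α,2α,3β,4β)-2,4-bis(3,4,5-trimethoxyphenyl)cyclobutane-1,3-diyl]dicarbonyl}bis(5,6-dihydropyridin-2(1H)-one) | COc1cc([C@H]2[C@H](C(=O)N3CCC=CC3=O)[C@H](c3cc(OC)c(OC)c(OC)c3)[C@H]2C(=O)N2CCC=CC2=O)cc(OC)c1OC | target

## Step count and risks

Total step count: 3. Longest linear sequence: 2 (1 → 2 → 6); the branch 3 → 4 is one step.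

The three steps most likely to fail, in order of risk, are step 3, step 1 and step 2.

Step 1 risk: the crystal form of 1 in hand may be photostable or may pack head-to-head, because the outcome depends entirely on the lattice. Fallback (solution photochemistry of a Lewis-acid complex instead of a crystal): setting out from 1, Fischer esterification (MeOH, catalytic H2SO4, reflux) gives methyl (E)-3,4,5-trimethoxycinnamate F1. Irradiation of F1 (Pyrex-filtered Hg lamp) in CH2Cl2 with BF3·OEt2 follows the known Lewis-acid-promoted photodimerisation of cinnamic esters, which favours the head-to-tail α-truxillate, and gives dimethyl hexamethoxy-α-truxillate F2. Saponification (LiOH, THF–H2O, rt, then HCl) comes back to the route at 2.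

Step 2 risk: 4 may hydrolyse on filtration or oligomerise by aza-Michael addition on distillation. Fallback (metal amidate instead of silyl transfer): setting out from 3, deprotonation with LiN(SiMe3)2 in THF at −78 °C gives lithium lactamate F3, which is acylated directly by the filtered CH2Cl2 solution of 5 (classical acylation of a lithium amidate by an acyl halide) and comes back to the route at 6.

Step 3 risk (the proposed new reaction): the fluoride chain may stall through adventitious water (protodesilylation to unreactive N–H lactam), stop at the mono-imide, or lose lactamate to conjugate addition on the product enimide. Fallback (known chemistry): setting out from 2, oxalyl chloride with catalytic DMF in CH2Cl2 gives hexamethoxy-α-truxilloyl dichloride F4, which is added at 0 °C to lactam 3 and Et3N in CH2Cl2 (classical N-acylation of a lactam by an acid chloride) and comes back to the route at 6.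

## Further compounds

F1 | step 1 | methyl (E)-3-(3,4,5-trimethoxyphenyl)prop-2-enoate | COC(=O)/C=C/c1cc(OC)c(OC)c(OC)c1
F2 | step 1 | dimethyl (1α,2α,3β,4β)-2,4-bis(3,4,5-trimethoxyphenyl)cyclobutane-1,3-dicarboxylate | COc1cc([C@H]2[C@H](C(=O)OC)[C@H](c3cc(OC)c(OC)c(OC)c3)[C@H]2C(=O)OC)cc(OC)c1OC
F3 | step 2 | lithium 6-oxo-3,6-dihydro-2H-pyridin-1-ide (lithium lactamate of 3) | [Li+].O=C1C=CCC[N-]1
F4 | step 3 | (1α,2α,3β,4β)-2,4-bis(3,4,5-trimethoxyphenyl)cyclobutane-1,3-dicarbonyl dichloride | COc1cc([C@H]2[C@H](C(=O)Cl)[C@H](c3cc(OC)c(OC)c(OC)c3)[C@H]2C(=O)Cl)cc(OC)c1OC
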